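Larch, hotter than elm on the same solid charge, ended with 38.9% side product where elm ended with 23.6%; the three new flasks are read from that comparison.

| setting | elm | larch | ash | green | teal | ochre |
|---|---|---|---|---|---|---|
| substrate | 0.050 M | 0.050 M | 0.050 M | 0.050 M | 0.050 M | 0.050 M |
| third reagent | 0.60 equiv | 0.90 equiv | 1.2 equiv | 1.20 equiv | 1.20 equiv | 1.20 equiv |
| gas | 9.9 mM (held) | 9.9 mM (held) | 9.9 mM (held) | 9.9 mM (held) | 9.9 mM (held) | 9.9 mM (held) |
| solid second reagent | 0.50 equiv | 0.50 equiv | 0.75 equiv | 0.500 equiv | 0.500 equiv | 0.500 equiv |
| temperature | 35 °C | 68 °C | 35 °C | 50 °C | 80 °C | 20 °C |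
| remark | run made earlier | run made earlier | run made earlier |  |  |  |
| time |  |  |  | 40 h | 40 h | 40 h |

| run | time / h | target / % | side product / % |
|---|---|---|---|
| elm | 5.00 | 4.4 | 21.4 |
| elm | 10.0 | 13.1 | 23.5 |
| elm | 20.0 | 22.1 | 24.4 |
| elm | 30.0 | 25.5 | 23.8 |
| elm | 60.0 | 26.0 | 23.6 |
| larch | 1.33 | 2.1 | 24.7 |
| larch | 3.00 | 8.9 | 39.0 |
| larch | 6.00 | 10.7 | 39.0 |
| larch | 10.0 | 10.8 | 39.5 |
| larch | 12.0 | 10.6 | 38.9 |
| ash | 12.0 | 31.3 | 30.2 |
| ash | 25.0 | 43.8 | 30.1 |
| ash | 40.0 | 44.7 | 30.2 |
| ash | 48.0 | 44.9 | 29.6 |
| ash | 60.0 | 44.9 | 30.1 |

(standard deviation of a reading: 0.3 percentage points)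

- at the start none of the gas is in solution
- at the start none of the solid second reagent is in solution

- the flask with the highest share of target in all that became target or side product ("all alike" if they lie within 1.5 percentage points) (green / teal / ochre / all alike)
- share of target in all that became target or side product, green
- share of target in all that became target or side product, teal
- share of target in all that became target or side product, ochre

Where did the earlier runs stop? Where target and side product together reached the solid charge: the last readings sum to 49.6% in elm, 49.5% in larch and 75.0% in ash. So the solid second reagent looks like the limiting reagent, and the question is how its charge divides.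

What measures the division? The side odds, side product per target once a flask has come to rest: 0.908 in elm, 3.67 in larch.

And at other temperatures? I let the logarithm of the odds run straight with temperature through elm and larch. Green gets 1.71, teal 6.10 and ochre 0.481, the last two reached beyond the range of the runs. As target shares these are 36.9%, 14.1% and 67.5%, so I name ochre.

Doesn't third reagent differ between those runs? It does, and I assume it has no effect. Ash cannot test that, since its solid charge differs too; its odds of 0.670 come with both changes at once.

Is ochre at rest by 40 h? Elm's odds at 10.0 h were 1.79, above its final value, so elm read low in target at that time. Elm took about 30.0 h to settle and larch 6.00 h; scaled the same way, I estimate 14.4 h for green and 62.3 h for ochre, longer than 40 h. I expect ochre below 67.5%.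

The forecast also names ochre, but with figures above mine, 45% for green, 17% for teal and 70% for ochre , holding that “the solid is limiting and all of it ends up as product”.

The flasks give 35.7% for green, 16.2% for teal and 63.3% for ochre.

    substrate + partner → intermediate A (k = 0.00516 M⁻¹ s⁻¹, Ea = 72.0 kJ mol⁻¹)
    second reagent + intermediate A → intermediate B (k = 0.00127 M⁻¹ s⁻¹, Ea = 52.0 kJ mol⁻¹)
    third reagent + intermediate B → target (k = 6.61 × 10⁻⁴ M⁻¹ s⁻¹, Ea = 53.0 kJ mol⁻¹)
    substrate + second reagent → side product (k = 4.40 × 10⁻⁴ M⁻¹ s⁻¹, Ea = 66.0 kJ mol⁻¹)
    gas ⇌ partner, rate k5*(csat - [partner]) (kL = 1.75 × 10⁻⁴ s⁻¹)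
    solid second reagent ⇌ second reagent, rate k6*(cs6 - [second reagent]) while solid is left; crystals form when [second reagent] > cs6 (solubility = 33.0 mM, k = 1.30 × 10⁻⁴ s⁻¹)
    (constants at 20 °C)

Green has come to rest: target stands at 17.8% after 20.0 h and 17.8% after 400 h, and its odds read 1.80 against my 1.71. Teal's share doesn't move over ten times the time. Ochre has not quite stopped: intermediate B at 2.41% goes to 0%, target climbs from 29.7% to 32.8%, side product stays at 17.2%, and the share reaches 65.5%.

Green's neighbour with 0.013 M of substrate, equivalents and time held: none of the earlier runs varied the substrate, so my reckoning carries green's odds of 1.71 across unchanged, a share of 36.9%. That flask gives 73.6%, with 36.8% target and 13.2% side product.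

All runs stem from a simulated flask from invented constants.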